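**Retrosynthetic overview**
1. Key disconnection, C6–O: ring-B oxygen is put on last, on the finished skeleton. Target 14 ⇒ enal 11 by γ-oxygenation of its silyl dienol ether from the face opposite the axial methyl groups (C–O bond, sets C6); 11 ⇒ 7-ene 9 by allylic C–H oxygenation at C17 (second C–O bond).
2. Rings: 9 ⇒ acyclic tetraene 8. Ring A (C4–C5 bond) and then ring B (C9–C10 bond) close in one enantioselective cationic cascade that ends by loss of H-7 (new method; sets C5, C9, C10).
3. Side chain, finished before cyclization: C16–O formate ⇒ allylic alcohol 7; C13–C16 ⇒ Stille hydroxymethylation of (E)-enol triflate 5; C11–C12 ⇒ dianion alkylation of methyl acetoacetate 1 with farnesyl bromide 2.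

Assumption: the target is taken exactly as the given SMILES, an ent-labdane (5R,6R,9S,10S; labdane numbering is used throughout); "IDPi" means the confined imidodiphosphorimidate Brønsted acid that cyclizes (3E,7E)-homofarnesol to ambrox.

**Step 1**
Reactants: 1 methyl acetoacetate; 2 (2E,6E)-farnesyl bromide
Product: 4 methyl (6E,10E)-7,11,15-trimethyl-3-oxohexadeca-6,10,14-trienoate, via methyl acetoacetate dianion 3 (not isolated)
Conditions: NaH, THF, 0 °C; n-BuLi, 0 °C; then 2, 0 °C → rt; aq. HCl
Reagents that add atoms: none
Why: Dianion (γ-selective) alkylation of a β-keto ester: the more basic terminal carbanion displaces the primary allylic bromide by SN2 and leaves the E-alkenes untouched; no stereocenter is formed.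

**Step 2**
Reactants: 4 methyl (6E,10E)-7,11,15-trimethyl-3-oxohexadeca-6,10,14-trienoate
Product: 5 methyl (2E,6E,10E)-7,11,15-trimethyl-3-(trifluoromethanesulfonyloxy)hexadeca-2,6,10,14-tetraenoate (OTf trans to CO2Me)
Conditions: Tf2O, 25% aq. Me4NOH, hexanes, 5 °C
Reagents that add atoms: triflic anhydride, O=S(=O)(OS(=O)(=O)C(F)(F)F)C(F)(F)F
Why: Stereoselective enol triflation of a β-keto ester: the non-chelated tetraalkylammonium enolate is O-sulfonylated in the E geometry (OTf trans to the ester), which fixes the C13=C14 geometry of the target.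

**Step 3**
Reactants: 5 the (E)-enol triflate; 6 (tributylstannyl)methanol
Product: 7 methyl (2E,6E,10E)-3-(hydroxymethyl)-7,11,15-trimethylhexadeca-2,6,10,14-tetraenoate (CH2OH trans to CO2Me)
Conditions: Pd(PPh3)4 (5 mol %), LiCl, 1,4-dioxane, 90 °C
Reagents that add atoms: none
Why: Stille coupling (hydroxymethyl transfer from tin): oxidative addition and reductive elimination keep the alkene geometry, and the trans arrangement of CH2OH and CO2Me rules out lactonization.

**Step 4**
Reactants: 7 the allylic alcohol
Product: 8 methyl (2E,6E,10E)-3-[(formyloxy)methyl]-7,11,15-trimethylhexadeca-2,6,10,14-tetraenoate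
Conditions: HCO2H, DCC, DMAP (cat.), CH2Cl2, 0 °C
Reagents that add atoms: formic acid, O=CO
Why: Steglich esterification of an unhindered primary allylic alcohol; the formate is a group of the target and also makes the enoate alkene too electron-poor to join the next cascade.

**Step 5**
Reactants: 8 the formyloxy tetraene
Product: 9 methyl (13E)-16-(formyloxy)-ent-labda-7,13-dien-15-oate (5R,9R,10R; trans-decalin, C9 chain and C10 methyl cis)
Conditions: IDPi (5 mol %; enantiomer matched to the required configuration of 9), (CF3)3COH–CH2Cl2, −30 °C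
Reagents that add atoms: none
Why: Proposed new method: an enantioselective proton-initiated polyene bicyclization that has no nucleophilic terminator and ends by regioselective proton loss; the confined chiral anion protonates the terminal trisubstituted alkene on one face inside its pocket and holds the chain in a chair–chair fold, so two anti (Stork–Eschenmoser) additions set C5, C10 and C9 (trans ring fusion, equatorial chain from the E-alkene), then the same anion, bound on the methyl-free face of the C8 cation, removes the axial H-7 that is aligned with the empty orbital, while the formyloxymethyl enoate cannot extend the cascade and any exocyclic 8(17)-isomer is re-protonated and funnelled to the 7-ene; closest known reaction type: chiral Brønsted acid (IDPi) or BINOL·SnCl4-mediated cyclization of homofarnesol to ambrox, where an OH group, not proton loss, ends the cascade.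

**Step 6**
Reactants: 9 the bicyclic 7-ene
Product: 11 methyl (13E)-16-(formyloxy)-17-oxo-ent-labda-7,13-dien-15-oate (5R,9S,10R; descriptor change is a CIP priority effect), via 17-alcohol 10 (not isolated)
Conditions: SeO2 (1.2 equiv), 1,4-dioxane, 80 °C
Reagents that add atoms: selenium dioxide, O=[Se]=O
Why: Riley allylic oxidation (ene reaction then [2,3]-sigmatropic shift): the only electron-rich alkene reacts, oxygen goes to the methyl group on its more substituted end (CH3 before the tertiary C9–H), further oxidation gives the conjugated aldehyde, and no stereocenter is touched.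

**Step 7**
Reactants: 11 the enal
Product: 14 methyl (13E)-16-(formyloxy)-6-hydroxy-17-oxo-ent-labda-7,13-dien-15-oate (5R,6R,9S,10S; target), via TBS dienol ether 12 (not isolated), via 6,7-epoxide 13 (not isolated)
Conditions: TBSOTf, Et3N, CH2Cl2, −78 → 0 °C; pentane filtration; DMDO, acetone, −78 °C; PPTS, THF–H2O, 0 °C
Reagents that add atoms: dimethyldioxirane, CC1(C)OO1; tert-butyldimethylsilyl triflate, CC(C)(C)[Si](C)(C)OS(=O)(=O)C(F)(F)F (its silyl group is carried only in 12 and 13)
Why: Vinylogous Rubottom oxidation: soft enolization gives the 1-silyloxy-1,3-diene, DMDO epoxidizes its terminal C6=C7 bond from the face opposite the axial C10 and C4 methyl groups, and hydrolytic opening returns the conjugated enal with the new equatorial 6-OH trans to the C10 methyl (6R).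

**Compound list**
1 | methyl acetoacetate | COC(=O)CC(C)=O | starting material
2 | (2E,6E)-farnesyl bromide | BrC/C=C(\C)CC/C=C(\C)CCC=C(C)C | starting material
3 | methyl acetoacetate dianion (Na/Li salt) | [Na+].[Li+].COC(=O)[CH-]C(=O)[CH2-] | intermediate
4 | methyl (6E,10E)-7,11,15-trimethyl-3-oxohexadeca-6,10,14-trienoate | COC(=O)CC(=O)CC/C=C(\C)CC/C=C(\C)CCC=C(C)C | intermediate
5 | methyl (2E,6E,10E)-7,11,15-trimethyl-3-(trifluoromethanesulfonyloxy)hexadeca-2,6,10,14-tetraenoate | COC(=O)/C=C(/OS(=O)(=O)C(F)(F)F)CC/C=C(\C)CC/C=C(\C)CCC=C(C)C | intermediate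
6 | (tributylstannyl)methanol | CCCC[Sn](CCCC)(CCCC)CO | starting material
7 | methyl (2E,6E,10E)-3-(hydroxymethyl)-7,11,15-trimethylhexadeca-2,6,10,14-tetraenoate | COC(=O)/C=C(/CO)CC/C=C(\C)CC/C=C(\C)CCC=C(C)C | intermediate
8 | methyl (2E,6E,10E)-3-[(formyloxy)methyl]-7,11,15-trimethylhexadeca-2,6,10,14-tetraenoate | COC(=O)/C=C(/COC=O)CC/C=C(\C)CC/C=C(\C)CCC=C(C)C | intermediate
9 | methyl (13E)-16-(formyloxy)-ent-labda-7,13-dien-15-oate (5R,9R,10R) | COC(=O)/C=C(\CC[C@@H]1C(C)=CC[C@@H]2C(C)(C)CCC[C@@]12C)COC=O | intermediate
10 | methyl (13E)-16-(formyloxy)-17-hydroxy-ent-labda-7,13-dien-15-oate | COC(=O)/C=C(\CC[C@@H]1C(CO)=CC[C@@H]2C(C)(C)CCC[C@@]12C)COC=O | intermediate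
11 | methyl (13E)-16-(formyloxy)-17-oxo-ent-labda-7,13-dien-15-oate (5R,9S,10R) | COC(=O)/C=C(\CC[C@@H]1C(C=O)=CC[C@@H]2C(C)(C)CCC[C@@]12C)COC=O | intermediate
12 | methyl (13E)-17-(tert-butyldimethylsilyloxy)-16-(formyloxy)-ent-labda-6,8(17),13-trien-15-oate (C8=C17 geometry not defined) | COC(=O)/C=C(\CC[C@@H]1C(=CO[Si](C)(C)C(C)(C)C)C=C[C@@H]2C(C)(C)CCC[C@@]12C)COC=O | intermediate
13 | methyl (13E)-17-(tert-butyldimethylsilyloxy)-6,7-epoxy-16-(formyloxy)-ent-labda-8(17),13-dien-15-oate (epoxide on the face opposite the C10 methyl) | COC(=O)/C=C(\CC[C@@H]1C(=CO[Si](C)(C)C(C)(C)C)[C@H]3O[C@H]3[C@@H]2C(C)(C)CCC[C@@]12C)COC=O | intermediate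
14 | methyl (13E)-16-(formyloxy)-6-hydroxy-17-oxo-ent-labda-7,13-dien-15-oate (5R,6R,9S,10S; 6-OH trans to the C10 methyl) | COC(=O)/C=C(\CC[C@@H]1C(C=O)=C[C@@H](O)[C@@H]2C(C)(C)CCC[C@@]12C)COC=O | target

**Step count**
Total steps: 7. Longest linear sequence: 7.

**Steps most likely to fail**

Step 5 (the proposed new step). Risks are low enantioselectivity, 8(17)- or 8(9)-alkene isomers, or a stop at the monocyclic stage. Fallback with known chemistry: it sets out from 8 and comes back at 9. Compound 8 is cyclized without asymmetric induction under classical superacid conditions (ClSO3H, 2-nitropropane, −78 °C), the established racemic cation–olefin bicyclization of polyprenoid esters. This gives 9 as the racemate, that is, together with its antipode methyl (5S,9S,10S)-(13E)-16-(formyloxy)labda-7,13-dien-15-oate F1. The two are separated by preparative SFC on a polysaccharide chiral stationary phase, and 9 goes on to step 6.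

Step 6. Risks are over-oxidation by hot SeO2 (hydroxylation of the tertiary allylic C9–H of the enal) and partial loss of the formate. The fallback gives up the selenium ene chemistry; it sets out from 9 and comes back at 10, and from there at 11. mCPBA/NaHCO3 epoxidizes the only electron-rich alkene from the face opposite the C10 methyl to give methyl (13E)-7,8-epoxy-16-(formyloxy)-ent-labd-13-en-15-oate F2. Excess Cp2TiCl (Cp2TiCl2, Mn, THF) opens the epoxide at C8, and hydrogen abstraction from the methyl group gives methyl (13E)-16-(formyloxy)-7-hydroxy-ent-labda-8(17),13-dien-15-oate F3. A perrhenate catalyst (Ph3SiOReO3, Et2O) moves the hydroxyl by 1,3-transposition to the primary position, which is compound 10, now isolated. MnO2 oxidizes 10 to 11.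

Step 7. Risks are slow γ-deprotonation at the hindered C6, oxygen transfer to the enol ether bond (α-attack at C8), and redox isomerization of the γ-hydroxy enal. The fallback replaces electrophilic oxygen transfer by a cycloaddition; it sets out from 11 and comes back at 14. Compound 12 is made as in step 7 but isolated. Singlet oxygen (O2, tetraphenylporphyrin, hν, CH2Cl2, −78 °C) adds [4+2] across C6 and C17, the only way the diene can react, again from the face opposite the axial methyl groups. This gives methyl (13E)-17-(tert-butyldimethylsilyloxy)-6,17-epidioxy-16-(formyloxy)-ent-labda-7,13-dien-15-oate F4. PPh3 cleaves the O–O bond, and the C17 silyl hemiacetal collapses to 14.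

**Further compounds**
F1 | step 5 | methyl (5S,9S,10S)-(13E)-16-(formyloxy)labda-7,13-dien-15-oate (antipode of 9) | COC(=O)/C=C(\CC[C@H]1C(C)=CC[C@H]2C(C)(C)CCC[C@]12C)COC=O
F2 | step 6 | methyl (13E)-7,8-epoxy-16-(formyloxy)-ent-labd-13-en-15-oate (epoxide opposite the C10 methyl) | COC(=O)/C=C(\CC[C@@H]1[C@@]3(C)O[C@H]3C[C@@H]2C(C)(C)CCC[C@@]12C)COC=O
F3 | step 6 | methyl (13E)-16-(formyloxy)-7-hydroxy-ent-labda-8(17),13-dien-15-oate (7-OH opposite the C10 methyl) | COC(=O)/C=C(\CC[C@@H]1C(=C)[C@@H](O)C[C@@H]2C(C)(C)CCC[C@@]12C)COC=O
F4 | step 7 | methyl (13E)-17-(tert-butyldimethylsilyloxy)-6,17-epidioxy-16-(formyloxy)-ent-labda-7,13-dien-15-oate (C17 configuration not defined) | COC(=O)/C=C(\CC[C@@H]1C3=C[C@@H](OOC3O[Si](C)(C)C(C)(C)C)[C@@H]2C(C)(C)CCC[C@@]12C)COC=O
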